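## Analysis of the target

1. Atom numbering: C1 is the methyl-bearing bridgehead, C2 the enol carbon, C3 the acylated carbon, C4 the ring ketone, C5 the second bridgehead, C6 the ring-fusion CH, C7 the CH2, C8 the bridging ketone, C9 the CMe2 carbon, C10 the CH that carries the carbinol, C11 the CH2, and C12 the carbinol carbon on C10.
2. The skeleton is a tricyclo[5.3.1.0^{1,5}]undecane: ring A (C1–C2–C3–C4–C5–C8) and ring B (C1–C7–C6–C5–C8) form a bicyclo[3.2.1]octane-2,4,8-trione, and the cyclopentane ring C (C5–C6–C9–C10–C11) is fused on the C5–C6 bond.
3. The stereocentres are C1, C5, C6 and C10 (all S) and the (R) centre of the 2-methylbutanoyl group on C3. Rings B and C form a cis-diquinane, and the C12 branch on C10 lies on its concave face, cis to C7 and C8. C1 is a bridgehead, so its configuration follows from C5 once ring A is closed.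
4. The side-chain centre is independent of the ring system and must be brought in intact.
5. Sensitive groups are the acidic, tautomeric enolised β-triketone, the C8 ketone between two quaternary carbons (open to retro-Claisen cleavage), the tertiary alcohol near C8 (dehydration, hemiketal formation) and the base-labile α-centre of the acyl group.
6. The difficulty is congestion: C1, C5 and C9 are quaternary, C6 sits between two of them, and ring C holds a quaternary carbon between two stereocentres, so closing that cyclopentane directly is unattractive.
7. The strategy rests on one feature: C10 carries a one-carbon oxygenated branch (C12) beside quaternary C9. This is the pattern left when a carbonyl carbon between C9 and C10 in a six-membered ring is expelled from the ring with migration of C9, so ring C can come from a cyclohexanone that a cycloaddition builds easily.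

## Retrosynthetic reasoning

**C3–acyl bond.** Cutting the exocyclic C3–C(=O) bond of 23 gives the bicyclic trione 20 and the acid 21. The cut is made here, and last, because it keeps the only stereocentre outside the ring system away from all enolate chemistry. C3 of 20 is the nucleophilic carbon of an enolised 1,3-diketone, so the forward reaction is O-acylation followed by a 1,3-acyl shift (through 22). It must leave the tertiary alcohol and the α-centre of the acyl group untouched.

**C3–C4 bond (ring A).** Cutting C3–C4 of 20 gives 19, which has an acetyl group on C1 and the methyl ester on C5. C4 is already at the acid oxidation level in the ester that activated the ring at the start of the synthesis. The forward reaction is an intramolecular Claisen condensation. It closes ring A and the bridged system in one step, and it only requires that the acetyl group and the ester be cis on ring B.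

**C1–C2 and C1–CH3 bonds.** 19 goes back through the aldol product 18 and the monomethyl ketone 17 to ketone 16. C1 is the only enolisable carbon beside C8, since C5 is quaternary. The methyl group is introduced first and the two-carbon unit second, so that the second electrophile enters on the convex face and ends cis to the C5 ester. The acetyl group is built by aldol addition and oxidation because direct C-acylation of a hindered, fully substituted enolate tends to give the enol ester.

**C12–CH3 bonds (carbinol).** The carbinol of 16 comes from the C10 methyl ester of 12 by two methyl additions, through ketone 14. C8 has to be masked during that step, which gives the dioxolanes 13 and 15. This is done directly after the key step: C10 can epimerise only while it carries an ester, so it is converted before any strong base is used.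

**C9–C10 bond (ring contraction, the key disconnection).** Re-inserting C12 between C9 and C10 turns the cyclopentane ester 12 into the six-membered 2-diazo ketone 10, by way of ketene 11. The forward reaction moves C9 from C12 to C10 with loss of nitrogen. C9 is the only group that can migrate, and C12 arrives on C10 at the ester oxidation level, ready for the carbinol. The reaction must favour rearrangement over carbene insertion, and the proton must reach C10 from the convex face.

**Diazo group at C10.** Diazo transfer needs an activating acyl group on C10. Base-mediated acylation of the free diketone would not tell C10 from C1, because the C8 ketone has its own enolisable CH2 at C1. The enol ether 7 is therefore used directly: its enol double bond already points from C12 to C10. A one-carbon electrophile at the formate level is added there (through acetal 8) to give the formyl ketone 9, and deformylative diazo transfer gives 10.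

**C5–C11 and C6–C9 bonds (cycloaddition).** Cutting both bonds of 7 gives the enone ester 4 and the silyloxy diene 6. One step then builds the cis-fused six-membered ring with both quaternary carbons C5 and C9. The polarity matches: the nucleophilic CMe2 terminus of 6 meets the electrophilic C6 of 4. The keto ester of 4 can chelate a chiral Lewis acid, which sets the absolute configuration of C5 and C6.

**Starting materials.** 4 comes from the keto ester 1 by selenenylation to 2 and selenoxide elimination (through 3). 6 comes from the vinyl ketone 5 by silylation of its only enolisable position.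

## Alternatives that were turned down

**Alternative 1:** This cuts C5–C6 and C1–C7 together and leads back to a flat aromatic precursor, the acylphloroglucinol A1, which carries the branched pentenyl chain on the carbon that becomes C5. In the forward key step a hypervalent iodine oxidant in a fluorinated alcohol turns the phenol into a phenoxonium (pentadienyl) cation, whose two ortho carbons add across the terminal vinyl group to give the triethylsilyl ether of the target, A2.
- For it: rings B and C and the stereocentres C1, C5 and C6 arise in one step; the acyl group is already in place; only desilylation remains; the aromatic precursor is assembled by ordinary phenol chemistry. On step count and convergence it is clearly stronger than the chosen route.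
- Against it: the only stereocentre that can steer the cycloaddition is C10 in a flexible tether beside a gem-dimethyl group, so face selection depends on tether conformation and not on a rigid element.
- Against it: the two-carbon partner is an unactivated monosubstituted alkene on a neopentyl carbon. A stepwise cationic path that closes the five-membered ring first would place charge on a primary carbon.
- Against it: the electron-poor trihydroxy acylphenol is hard to oxidise, and its cation can be trapped by solvent or by its own hydroxyl groups. A1 also needs its own enantioselective synthesis of the C10 centre.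
- In exchange for more steps, the chosen strategy forms each skeletal bond by a reaction with a close analogy on the same substrate class, and it fixes C5, C6 and C1 by catalyst control and ring constraints, not by remote induction.

**Alternative 2:** This takes ring C as the cyclopentane of a norbornene and cuts C5–C6 and C10–C11. In the forward key step the spiro diene A3 and the silyloxymethyl acrolein A4 combine under a chiral cationic oxazaborolidine Lewis acid to give the norbornene aldehyde A5. The spiro cyclopropane is the latent gem-dimethyl group of C9, and the ring double bond is to be cleaved into C7 and C12.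
- For it: this class of cycloaddition is among the most dependable enantioselective reactions, and C5, C6 and C10 are set at once. The cis relation of the C10 branch to C7 is built in by the bicycle. On that point it is stronger than the chosen route, which relies on a kinetic protonation.
- Against it: after A5 neither ring A nor ring B exists. Cleaving the alkene gives two similar carbonyl termini that must be told apart.
- Against it: ring B must then be closed through the quaternary C1, ring A must be added, the cyclopropane needs forcing hydrogenolysis, and several redox and protecting-group steps are required. The step count would be well above that of the chosen route.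
- The chosen strategy has ring B from the first step, with C8 already a ketone that first activates the dienophile and later C1. Nothing has to be differentiated after a cleavage, and the end-game is short.

**Alternative 3:** This cuts C5–C8 and leads back to the ring-C-fused cycloheptane-1,3-dione A6, which carries on C1 the methyl group and the ester that becomes C8. In the forward key step two equivalents of a lithium silylamide base give the C3/C5 dianion, whose C5 terminus attacks the ester across the ring to give the silyl-protected trione A7.
- For it: the dianion is regiochemically unambiguous; the product is a stabilised enolate, so the condensation is driven forward; no photochemistry or diazo chemistry is needed; C5 needs no external control, because the ester on C1 dictates it. A7 is the silyl ether of compound 20, so the end-game is the same. The key step itself is thermodynamically more secure than the photolysis chosen here.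
- Against it: a tertiary enolate carbon must attack a neopentyl ester across a seven-membered ring to make a quaternary bridgehead.
- Against it: the stereochemical burden moves to A6. C1 must be set relative to C6 and C10 across a flexible ring, and ring C with its C9/C10 congestion still has to be made, which this strategy does not address. Reaching A6 would take at least as many steps as reaching 19.
- The chosen strategy solves the ring-C problem explicitly and sets C1 last, by face-selective chemistry on a rigid diquinane.

Key step: step 7

Assumption: the enantiomer of the tert-butyl bis(oxazoline) complex of Cu(OSO2CF3)2 that exposes the face of chelated 4 leading to the (5S,6S) adduct 7 is fixed in a first screen, and the route is written for it.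

## Route

**Step 1**
Reactants: 1 methyl 2-oxocyclopentane-1-carboxylate
Product: 2 methyl 2-oxo-1-(phenylselanyl)cyclopentane-1-carboxylate (racemic)
Conditions: PhSeCl, pyridine, CH2Cl2, 0 °C → rt
Reagents that add atoms: phenylselenyl chloride, Cl[Se]c1ccccc1
Why: α-Selenenylation of the β-keto ester enol at its doubly activated carbon, the only nucleophilic position; pyridine takes up the HCl.

**Step 2**
Reactants: 2 methyl 2-oxo-1-(phenylselanyl)cyclopentane-1-carboxylate
Product: 4 methyl 5-oxocyclopent-1-ene-1-carboxylate, via selenoxide 3 (not isolated)
Conditions: H2O2 (30 % aq.), CH2Cl2, 0 °C → rt; used at once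
Reagents that add atoms: none
Why: Selenoxide elimination: oxidation at selenium is followed by syn-elimination towards the only β-hydrogens, on the ring CH2 that becomes C6; the doubly activated enone is used directly because it oligomerises on standing.

**Step 3**
Reactants: 5 4-methylpent-1-en-3-one
Product: 6 tert-butyl(dimethyl)[(4-methylpenta-1,3-dien-3-yl)oxy]silane
Conditions: tert-butyldimethylsilyl trifluoromethanesulfonate, Et3N, Et2O, 0 °C
Reagents that add atoms: tert-butyldimethylsilyl trifluoromethanesulfonate, CC(C)(C)[Si](C)(C)OS(=O)(=O)C(F)(F)F
Why: Soft enolisation (silyl triflate and amine) of the vinyl ketone; the isopropyl methine is the only enolisable position, so the 2-silyloxy diene with a dimethyl-substituted terminus is the only possible isomer.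

**Step 4**
Reactants: 4 methyl 5-oxocyclopent-1-ene-1-carboxylate; 6 tert-butyl(dimethyl)[(4-methylpenta-1,3-dien-3-yl)oxy]silane
Product: 7 methyl (3aS,7aS)-5-{[tert-butyl(dimethyl)silyl]oxy}-4,4-dimethyl-1-oxo-1,2,3,3a,4,7-hexahydro-7aH-indene-7a-carboxylate (cis-fused; 5S,6S in target numbering)
Conditions: Cu(OSO2CF3)2 (10 mol %), 2,2'-(propane-2,2-diyl)bis(4-tert-butyl-4,5-dihydro-1,3-oxazole) (11 mol %, in the antipode that leads to (3aS,7aS)-7), CH2Cl2, 4 Å molecular sieves, −78 → −20 °C
Reagents that add atoms: none
Why: Lewis acid-catalysed Diels–Alder reaction (at its asynchronous limit a Mukaiyama–Michael/Michael sequence) of a chelating 2-alkoxycarbonyl cycloalkenone with a 2-silyloxy diene: the nucleophilic CMe2 terminus bonds to the enone β-carbon C6 and the CH2 terminus to C5. The cyclic dienophile enforces the cis ring fusion, and the tert-butyl groups of the square-planar divalent copper chelate select the enone face, which sets C5 and C6.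

**Step 5**
Reactants: 7 methyl (3aS,7aS)-5-{[tert-butyl(dimethyl)silyl]oxy}-4,4-dimethyl-1-oxo-1,2,3,3a,4,7-hexahydro-7aH-indene-7a-carboxylate
Product: 9 methyl (3aS,7aS)-6-(hydroxymethylidene)-4,4-dimethyl-1,5-dioxooctahydro-7aH-indene-7a-carboxylate, via dimethyl acetal 8 (not isolated)
Conditions: HC(OCH3)3, trimethylsilyl trifluoromethanesulfonate (10 mol %), CH2Cl2, −78 °C; then 1 M HCl, THF, rt
Reagents that add atoms: trimethyl orthoformate, COC(OC)OC; water, O
Why: Mukaiyama-type condensation of the silyl enol ether with the dimethoxycarbenium ion; the position of the enol double bond in 7 makes C10 the only reacting carbon, so the enolisable C1 beside the C8 ketone never comes into play. Acid hydrolysis unmasks the formyl group, which rests as its enol.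

**Step 6**
Reactants: 9 methyl (3aS,7aS)-6-(hydroxymethylidene)-4,4-dimethyl-1,5-dioxooctahydro-7aH-indene-7a-carboxylate
Product: 10 methyl (3aS,7aS)-6-diazo-4,4-dimethyl-1,5-dioxooctahydro-7aH-indene-7a-carboxylate
Conditions: 4-acetamidobenzenesulfonyl azide, Et3N, CH3CN, 0 °C → rt
Reagents that add atoms: 4-acetamidobenzenesulfonyl azide, CC(=O)Nc1ccc(cc1)S(=O)(=O)N=[N+]=[N-]
Why: Deformylative (Regitz) diazo transfer: the amine-generated enolate of the formyl ketone adds to the sulfonyl azide and the adduct collapses with loss of the N-formyl sulfonamide. The simple C8 ketone is not acidic enough to react under these conditions, so the diazo group can only appear on C10.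

**Step 7**
Reactants: 10 methyl (3aS,7aS)-6-diazo-4,4-dimethyl-1,5-dioxooctahydro-7aH-indene-7a-carboxylate
Product: 12 dimethyl (2S,3aS,6aS)-1,1-dimethyl-4-oxohexahydropentalene-2,3a(1H)-dicarboxylate (cis-diquinane, C10 ester on the concave face), via ketene 11 (not isolated)
Conditions: hν (365 nm), CH3OH (degassed), rt
Reagents that add atoms: methanol, CO
Why: Excitation of the diazo ketone at its long-wavelength band, where the C8 ketone does not absorb and so escapes α-cleavage, expels N2 while C9, the only substituent on the carbonyl carbon C12, shifts from C12 to C10. The diazo ketone is locked s-cis in the ring, so the shift is concerted with nitrogen loss, which disfavours O–H insertion into the solvent and hydride shift from C11. The ketene 11, exocyclic to the new five-membered ring, adds methanol to give an ester enol that tautomerises by protonation at C10. The closest known reaction type is the photochemical Wolff ring contraction of cyclic 2-diazo ketones flanked by a quaternary carbon to ring-contracted esters. Ring C is closed not by a cyclisation but by a 1,2-shift that excises C12 from the six-membered ring, so no ring-closure constraint applies and the congested C9–C10 bond forms from within an existing ring. The new stereocentre C10 is controlled by the cis-diquinane: the proton should arrive on the convex face, away from ring B, which leaves the ester on the concave face, cis to C7 and C8. The step needs rearrangement over insertion, which the s-cis geometry and direct irradiation secure, and kinetic, not thermodynamic, protonation, which neutral methanol at room temperature without any base secures. C5 and C6 are not touched.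

**Step 8**
Reactants: 12 dimethyl (2S,3aS,6aS)-1,1-dimethyl-4-oxohexahydropentalene-2,3a(1H)-dicarboxylate
Product: 13 dimethyl (2'S,3a'S,6a'S)-1',1'-dimethylhexahydro-1'H-spiro[[1,3]dioxolane-2,4'-pentalene]-2',3a'-dicarboxylate
Conditions: Me3SiOCH2CH2OSiMe3, trimethylsilyl trifluoromethanesulfonate (cat.), CH2Cl2, −78 → 0 °C
Reagents that add atoms: 1,2-bis(trimethylsilyloxy)ethane, C[Si](C)(C)OCCO[Si](C)(C)C
Why: Acetalisation under Noyori conditions (aprotic, silyl triflate-catalysed, driven by formation of the disiloxane) converts the only ketone; with no protic acid or base present, the C10 ester can neither epimerise nor transesterify.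

**Step 9**
Reactants: 13 dimethyl (2'S,3a'S,6a'S)-1',1'-dimethylhexahydro-1'H-spiro[[1,3]dioxolane-2,4'-pentalene]-2',3a'-dicarboxylate
Product: 15 methyl (2'S,3a'S,6a'S)-2'-(2-hydroxypropan-2-yl)-1',1'-dimethylhexahydro-1'H-spiro[[1,3]dioxolane-2,4'-pentalene]-3a'-carboxylate, via methyl ketone 14 (not isolated)
Conditions: CH3MgBr (4 equiv), CeCl3 (anhydrous), THF, −78 → 0 °C; aq. NH4Cl
Reagents that add atoms: methylmagnesium bromide, C[Mg]Br
Why: Double Grignard addition to an ester through the methyl ketone: the C10 ester sits on a secondary carbon, whereas the C5 ester sits on a quaternary carbon flanked by the dioxolane and the ring fusion and should form its tetrahedral intermediate far more slowly. CeCl3 suppresses enolisation of the ester and of ketone 14, so C10 keeps its configuration and afterwards can no longer epimerise.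

**Step 10**
Reactants: 15 methyl (2'S,3a'S,6a'S)-2'-(2-hydroxypropan-2-yl)-1',1'-dimethylhexahydro-1'H-spiro[[1,3]dioxolane-2,4'-pentalene]-3a'-carboxylate
Product: 16 methyl (2S,3aS,6aS)-2-(2-hydroxypropan-2-yl)-1,1-dimethyl-4-oxohexahydropentalene-3a(1H)-carboxylate
Conditions: 1 M HCl, THF, rt → 40 °C
Reagents that add atoms: water, O
Why: Acid-catalysed acetal hydrolysis; the tertiary alcohol and the neopentyl ester should tolerate dilute aqueous acid, and any hemiketal between the C8 ketone and the cis carbinol is in equilibrium with 16.

**Step 11**
Reactants: 16 methyl (2S,3aS,6aS)-2-(2-hydroxypropan-2-yl)-1,1-dimethyl-4-oxohexahydropentalene-3a(1H)-carboxylate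
Product: 17 methyl (2S,3aS,5R,6aS)-2-(2-hydroxypropan-2-yl)-1,1,5-trimethyl-4-oxohexahydropentalene-3a(1H)-carboxylate (methyl on the convex face expected; the C1 epimer serves equally)
Conditions: LiN(iPr)2 (2.1 equiv), THF, −78 °C; CH3I, −78 → −20 °C
Reagents that add atoms: iodomethane, CI
Why: Kinetic enolate alkylation: after deprotonation of the hydroxyl group, C1 is the only enolisable carbon because C5 is quaternary, and the lithium alkoxide does not compete for CH3I at low temperature. The configuration at C1 is erased again in step 12.

**Step 12**
Reactants: 17 methyl (2S,3aS,5R,6aS)-2-(2-hydroxypropan-2-yl)-1,1,5-trimethyl-4-oxohexahydropentalene-3a(1H)-carboxylate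
Product: 18 methyl (2S,3aS,5S,6aS)-5-(1-hydroxyethyl)-2-(2-hydroxypropan-2-yl)-1,1,5-trimethyl-4-oxohexahydropentalene-3a(1H)-carboxylate (mixture at the new carbinol carbon)
Conditions: LiN(iPr)2 (2.2 equiv), THF, −78 → −40 °C; CH3CHO, −78 °C; CH3CO2H, −78 °C
Reagents that add atoms: acetaldehyde, CC=O
Why: Aldol addition of the fully substituted lithium enolate: the aldehyde should approach C1 on the convex face, away from ring C and the endo carbinol group, so the new C1–C2 bond is cis to the C5 ester and the methyl group ends on the concave face, which sets C1. The cold acidic quench guards against retro-aldol cleavage, and the side-chain carbinol centre is oxidised in the next step.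

**Step 13**
Reactants: 18 methyl (2S,3aS,5S,6aS)-5-(1-hydroxyethyl)-2-(2-hydroxypropan-2-yl)-1,1,5-trimethyl-4-oxohexahydropentalene-3a(1H)-carboxylate
Product: 19 methyl (2S,3aS,5S,6aS)-5-acetyl-2-(2-hydroxypropan-2-yl)-1,1,5-trimethyl-4-oxohexahydropentalene-3a(1H)-carboxylate
Conditions: Dess–Martin periodinane, CH2Cl2, 0 °C → rt
Reagents that add atoms: none
Why: Dess–Martin oxidation of the secondary alcohol under nearly neutral conditions; the tertiary alcohol cannot be oxidised, and the non-enolisable 1,3-diketone is not exposed to nucleophiles that would cleave it.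

**Step 14**
Reactants: 19 methyl (2S,3aS,5S,6aS)-5-acetyl-2-(2-hydroxypropan-2-yl)-1,1,5-trimethyl-4-oxohexahydropentalene-3a(1H)-carboxylate
Product: 20 (1R,3S,5S,7S)-8-hydroxy-3-(2-hydroxypropan-2-yl)-4,4,7-trimethyltricyclo[5.3.1.0^{1,5}]undec-8-ene-10,11-dione (enol form of the 2,4,8-trione in target numbering)
Conditions: LiN(SiMe3)2 (3.2 equiv), THF, −78 → 0 °C; then 1 M HCl
Reagents that add atoms: none
Why: Intramolecular Claisen (Dieckmann-type) condensation: the acetyl enolate, the only carbon enolate that can form, attacks the cis-disposed C5 ester in a 6-exo-trig closure of ring A, as in the known cyclisation of cis-3-acetylcyclopentanecarboxylates to bicyclo[3.2.1]octane-2,4-diones. Deprotonation of the product at C3 drives the reaction and shields the C8 ketone from retro-Claisen cleavage.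

**Step 15**
Reactants: 20 (1R,3S,5S,7S)-8-hydroxy-3-(2-hydroxypropan-2-yl)-4,4,7-trimethyltricyclo[5.3.1.0^{1,5}]undec-8-ene-10,11-dione; 21 (R)-2-methylbutanoic acid
Product: 23 (1S,3S,5S,7S)-8-hydroxy-3-(2-hydroxypropan-2-yl)-4,4,7-trimethyl-9-[(2R)-2-methylbutanoyl]tricyclo[5.3.1.0^{1,5}]undec-8-ene-10,11-dione (CNP0207052.1), via enol ester 22 (not isolated)
Conditions: N,N'-dicyclohexylcarbodiimide, 4-(dimethylamino)pyridine (1.2 equiv), CH2Cl2, 0 °C → rt
Reagents that add atoms: none
Why: Carbodiimide-mediated O-acylation of the acidic enol followed by the 4-(dimethylamino)pyridine-promoted 1,3-acyl shift to C3, the usual way to 2-acylcycloalkane-1,3-diones. The hindered tertiary alcohol should not be acylated, and with no stronger base present the α-centre of the acyl group should be retained.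

## Compound list

1 | methyl 2-oxocyclopentane-1-carboxylate | COC(=O)C1CCCC1=O | starting material
2 | methyl 2-oxo-1-(phenylselanyl)cyclopentane-1-carboxylate (racemic) | COC(=O)C1([Se]c2ccccc2)CCCC1=O | intermediate
3 | methyl 2-oxo-1-(phenylseleninyl)cyclopentane-1-carboxylate (selenoxide, not isolated) | COC(=O)C1([Se](=O)c2ccccc2)CCCC1=O | intermediate
4 | methyl 5-oxocyclopent-1-ene-1-carboxylate | COC(=O)C1=CCCC1=O | intermediate
5 | 4-methylpent-1-en-3-one | CC(C)C(=O)C=C | starting material
6 | tert-butyl(dimethyl)[(4-methylpenta-1,3-dien-3-yl)oxy]silane | C=CC(O[Si](C)(C)C(C)(C)C)=C(C)C | intermediate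
7 | methyl (3aS,7aS)-5-{[tert-butyl(dimethyl)silyl]oxy}-4,4-dimethyl-1-oxo-1,2,3,3a,4,7-hexahydro-7aH-indene-7a-carboxylate | CC(C)(C)[Si](C)(C)OC1=CC[C@@]2(C(=O)OC)C(=O)CC[C@H]2C1(C)C | intermediate
8 | methyl (3aS,7aS)-6-(dimethoxymethyl)-4,4-dimethyl-1,5-dioxooctahydro-7aH-indene-7a-carboxylate (both C6 epimers, not isolated) | COC(OC)C1C[C@@]2(C(=O)OC)C(=O)CC[C@H]2C(C)(C)C1=O | intermediate
9 | methyl (3aS,7aS)-6-(hydroxymethylidene)-4,4-dimethyl-1,5-dioxooctahydro-7aH-indene-7a-carboxylate | OC=C1C[C@@]2(C(=O)OC)C(=O)CC[C@H]2C(C)(C)C1=O | intermediate
10 | methyl (3aS,7aS)-6-diazo-4,4-dimethyl-1,5-dioxooctahydro-7aH-indene-7a-carboxylate | [N-]=[N+]=C1C[C@@]2(C(=O)OC)C(=O)CC[C@H]2C(C)(C)C1=O | intermediate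
11 | methyl (3aS,6aS)-1,1-dimethyl-4-oxo-2-(oxomethylidene)hexahydropentalene-3a(1H)-carboxylate (ketene, not isolated) | O=C=C1C[C@@]2(C(=O)OC)C(=O)CC[C@H]2C1(C)C | intermediate
12 | dimethyl (2S,3aS,6aS)-1,1-dimethyl-4-oxohexahydropentalene-2,3a(1H)-dicarboxylate | COC(=O)[C@H]1C[C@@]2(C(=O)OC)C(=O)CC[C@H]2C1(C)C | intermediate
13 | dimethyl (2'S,3a'S,6a'S)-1',1'-dimethylhexahydro-1'H-spiro[[1,3]dioxolane-2,4'-pentalene]-2',3a'-dicarboxylate | COC(=O)[C@H]1C[C@@]2(C(=O)OC)C3(OCCO3)CC[C@H]2C1(C)C | intermediate
14 | methyl (2'S,3a'S,6a'S)-2'-acetyl-1',1'-dimethylhexahydro-1'H-spiro[[1,3]dioxolane-2,4'-pentalene]-3a'-carboxylate (not isolated) | CC(=O)[C@H]1C[C@@]2(C(=O)OC)C3(OCCO3)CC[C@H]2C1(C)C | intermediate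
15 | methyl (2'S,3a'S,6a'S)-2'-(2-hydroxypropan-2-yl)-1',1'-dimethylhexahydro-1'H-spiro[[1,3]dioxolane-2,4'-pentalene]-3a'-carboxylate | CC(C)(O)[C@H]1C[C@@]2(C(=O)OC)C3(OCCO3)CC[C@H]2C1(C)C | intermediate
16 | methyl (2S,3aS,6aS)-2-(2-hydroxypropan-2-yl)-1,1-dimethyl-4-oxohexahydropentalene-3a(1H)-carboxylate | CC(C)(O)[C@H]1C[C@@]2(C(=O)OC)C(=O)CC[C@H]2C1(C)C | intermediate
17 | methyl (2S,3aS,5R,6aS)-2-(2-hydroxypropan-2-yl)-1,1,5-trimethyl-4-oxohexahydropentalene-3a(1H)-carboxylate | CC(C)(O)[C@H]1C[C@@]2(C(=O)OC)C(=O)[C@H](C)C[C@H]2C1(C)C | intermediate
18 | methyl (2S,3aS,5S,6aS)-5-(1-hydroxyethyl)-2-(2-hydroxypropan-2-yl)-1,1,5-trimethyl-4-oxohexahydropentalene-3a(1H)-carboxylate (mixture at the hydroxyethyl carbon) | CC(C)(O)[C@H]1C[C@@]2(C(=O)OC)C(=O)[C@](C)(C(C)O)C[C@H]2C1(C)C | intermediate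
19 | methyl (2S,3aS,5S,6aS)-5-acetyl-2-(2-hydroxypropan-2-yl)-1,1,5-trimethyl-4-oxohexahydropentalene-3a(1H)-carboxylate | CC(C)(O)[C@H]1C[C@@]2(C(=O)OC)C(=O)[C@](C)(C(C)=O)C[C@H]2C1(C)C | intermediate
20 | (1R,3S,5S,7S)-8-hydroxy-3-(2-hydroxypropan-2-yl)-4,4,7-trimethyltricyclo[5.3.1.0^{1,5}]undec-8-ene-10,11-dione | C1=C(O)[C@]2(C)C[C@H]3C(C)(C)[C@@H](C(C)(C)O)C[C@@]3(C1=O)C2=O | intermediate
21 | (R)-2-methylbutanoic acid | CC[C@@H](C)C(=O)O | starting material
22 | (1R,3S,5S,7S)-3-(2-hydroxypropan-2-yl)-4,4,7-trimethyl-10,11-dioxotricyclo[5.3.1.0^{1,5}]undec-8-en-8-yl (2R)-2-methylbutanoate (enol ester, not isolated) | C1=C(OC(=O)[C@H](C)CC)[C@]2(C)C[C@H]3C(C)(C)[C@@H](C(C)(C)O)C[C@@]3(C1=O)C2=O | intermediate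
23 | (1S,3S,5S,7S)-8-hydroxy-3-(2-hydroxypropan-2-yl)-4,4,7-trimethyl-9-[(2R)-2-methylbutanoyl]tricyclo[5.3.1.0^{1,5}]undec-8-ene-10,11-dione | CC[C@@H](C)C(=O)C1=C(O)[C@]2(C)C[C@H]3C(C)(C)[C@@H](C(C)(C)O)C[C@@]3(C1=O)C2=O | target

## Step count and least certain steps

Total: 15 steps. Longest linear sequence: 14 steps (1 to 23 through steps 1, 2 and 4–15); step 3 is a one-step branch.

**Step 7 (key step).** The most likely failure is poor facial selectivity in the protonation at C10. The angular ester on C5 also lies on the convex face, so the difference between the two faces may be modest. Insertion of the carbene into the solvent O–H bond is a lesser risk.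

The fallback replaces kinetic protonation by hydrogenation from the convex face. It sets out from 12 obtained together with its C10 epimer, the epimeric keto diester F1, and comes back at 13. The mixture is acetalised as in step 8, which gives 13 together with the epimeric dioxolane F2. Deprotonation of the mixture at C10 with LiN(iPr)2 and trapping with PhSeBr gives the α-phenylselanyl ester F3. H2O2 oxidises it to the selenoxide F4, which eliminates towards C11, the only carbon with a β-hydrogen, to give the cyclopentene diester F5. Hydrogenation over Pd/C should add hydrogen to C10 and C11 from the convex face, opposite the dioxolane, and return 13 with the ester on the concave face.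

**Step 4.** Two things may go wrong. Silyl triflate released during the reaction can catalyse an unselective background reaction and erode the enantioselectivity. The fully substituted diene terminus reacts slowly, which gives 4 time to oligomerise.

The fallback raises the enantiomeric purity by separating diastereomers with a chiral diol that also serves as the C8 protecting group, so no step is added. It sets out from 12 of insufficient enantiomeric purity and comes back at 16. Acetalisation with (2R,3R)-butane-2,3-diol under acid catalysis with removal of water gives the dimethyldioxolane diester F6. The diastereomer that arises from the minor enantiomer, F7, is removed by chromatography or crystallisation; the C2-symmetric diol creates no new stereocentre at C8. F6 is treated with CH3MgBr and CeCl3 as in step 9 and gives, through the methyl ketone F8, the carbinol F9. Aqueous acid as in step 10 then gives 16.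

**Step 9.** The two hindered esters may not be discriminated well enough, or the C10 ester, on the concave face beside the dioxolane, may not react before enolisation sets in.

The fallback makes the C12 carbonyl more reactive by class than the C5 ester. It sets out from 10 and comes back at 15. Photolysis of 10 as in step 7, but in THF containing N,O-dimethylhydroxylamine, traps ketene 11 as the N-methoxy-N-methyl amide F10. Acetalisation as in step 8 gives its dioxolane F11. CH3MgBr converts the amide cleanly into the methyl ketone 14, which is isolated here, and a second addition of CH3MgBr with CeCl3 to the ketone gives 15 while the C5 ester stays untouched.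

**Step 12.** The aldol addition may revert at the congested quaternary carbon (retro-aldol), and the aldehyde may condense with itself under the basic conditions.

The fallback uses an irreversible Lewis acid-mediated Mukaiyama aldol addition of an isolated silyl enol ether. It sets out from 17 and comes back at 18. Trimethylsilyl trifluoromethanesulfonate and Et3N convert 17 into the bis-silyl compound F12, the trimethylsilyl enol ether of the C8 ketone with the carbinol as its trimethylsilyl ether. F12 is treated with CH3CHO and BF3·OEt2 at −78 °C, and aqueous acid work-up removes the silyl groups and gives 18.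

**Step 14.** The tertiary alkoxide may attack C8 and cleave a C8–C bond (retro-Claisen) in competition with the ring closure.

The fallback removes the alkoxide by protection. It sets out from 19 and comes back at 20. Triethylsilyl trifluoromethanesulfonate and 2,6-lutidine give the triethylsilyl ether F13. LiN(SiMe3)2 closes ring A to the silyl-protected trione F14 (identical with A7), and HF·pyridine in THF removes the silyl group to give 20.

## Further compounds

F1 | step 7 | dimethyl (2R,3aS,6aS)-1,1-dimethyl-4-oxohexahydropentalene-2,3a(1H)-dicarboxylate (C10 epimer of 12) | COC(=O)[C@@H]1C[C@@]2(C(=O)OC)C(=O)CC[C@H]2C1(C)C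
F2 | step 7 | dimethyl (2'R,3a'S,6a'S)-1',1'-dimethylhexahydro-1'H-spiro[[1,3]dioxolane-2,4'-pentalene]-2',3a'-dicarboxylate (C10 epimer of 13) | COC(=O)[C@@H]1C[C@@]2(C(=O)OC)C3(OCCO3)CC[C@H]2C1(C)C
F3 | step 7 | dimethyl (3a'S,6a'R)-1',1'-dimethyl-2'-(phenylselanyl)hexahydro-1'H-spiro[[1,3]dioxolane-2,4'-pentalene]-2',3a'-dicarboxylate (mixture at C2') | COC(=O)C1([Se]c3ccccc3)C[C@@]2(C(=O)OC)C4(OCCO4)CC[C@H]2C1(C)C
F4 | step 7 | dimethyl (3a'S,6a'R)-1',1'-dimethyl-2'-(phenylseleninyl)hexahydro-1'H-spiro[[1,3]dioxolane-2,4'-pentalene]-2',3a'-dicarboxylate (selenoxide, not isolated) | COC(=O)C1([Se](=O)c3ccccc3)C[C@@]2(C(=O)OC)C4(OCCO4)CC[C@H]2C1(C)C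
F5 | step 7 | dimethyl (3a'S,6a'S)-1',1'-dimethyl-1',5',6',6a'-tetrahydro-3a'H-spiro[[1,3]dioxolane-2,4'-pentalene]-2',3a'-dicarboxylate | COC(=O)C1=C[C@@]2(C(=O)OC)C3(OCCO3)CC[C@H]2C1(C)C
F6 | step 4 | dimethyl (2'S,3a'S,4R,5R,6a'S)-1',1',4,5-tetramethylhexahydro-1'H-spiro[[1,3]dioxolane-2,4'-pentalene]-2',3a'-dicarboxylate | COC(=O)[C@H]1C[C@@]2(C(=O)OC)C3(O[C@H](C)[C@@H](C)O3)CC[C@H]2C1(C)C
F7 | step 4 | dimethyl (2'R,3a'R,4R,5R,6a'R)-1',1',4,5-tetramethylhexahydro-1'H-spiro[[1,3]dioxolane-2,4'-pentalene]-2',3a'-dicarboxylate (diastereomer from the minor enantiomer) | COC(=O)[C@@H]1C[C@]2(C(=O)OC)C3(O[C@H](C)[C@@H](C)O3)CC[C@@H]2C1(C)C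
F8 | step 4 | methyl (2'S,3a'S,4R,5R,6a'S)-2'-acetyl-1',1',4,5-tetramethylhexahydro-1'H-spiro[[1,3]dioxolane-2,4'-pentalene]-3a'-carboxylate (not isolated) | CC(=O)[C@H]1C[C@@]2(C(=O)OC)C3(O[C@H](C)[C@@H](C)O3)CC[C@H]2C1(C)C
F9 | step 4 | methyl (2'S,3a'S,4R,5R,6a'S)-2'-(2-hydroxypropan-2-yl)-1',1',4,5-tetramethylhexahydro-1'H-spiro[[1,3]dioxolane-2,4'-pentalene]-3a'-carboxylate | CC(C)(O)[C@H]1C[C@@]2(C(=O)OC)C3(O[C@H](C)[C@@H](C)O3)CC[C@H]2C1(C)C
F10 | step 9 | methyl (2S,3aS,6aS)-2-[methoxy(methyl)carbamoyl]-1,1-dimethyl-4-oxohexahydropentalene-3a(1H)-carboxylate | CON(C)C(=O)[C@H]1C[C@@]2(C(=O)OC)C(=O)CC[C@H]2C1(C)C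
F11 | step 9 | methyl (2'S,3a'S,6a'S)-2'-[methoxy(methyl)carbamoyl]-1',1'-dimethylhexahydro-1'H-spiro[[1,3]dioxolane-2,4'-pentalene]-3a'-carboxylate | CON(C)C(=O)[C@H]1C[C@@]2(C(=O)OC)C3(OCCO3)CC[C@H]2C1(C)C
F12 | step 12 | methyl (2S,3aS,6aS)-1,1,5-trimethyl-4-[(trimethylsilyl)oxy]-2-{2-[(trimethylsilyl)oxy]propan-2-yl}-2,3,6,6a-tetrahydropentalene-3a(1H)-carboxylate | C[Si](C)(C)OC(C)(C)[C@H]1C[C@@]2(C(=O)OC)C(O[Si](C)(C)C)=C(C)C[C@H]2C1(C)C
F13 | step 14 | methyl (2S,3aS,5S,6aS)-5-acetyl-1,1,5-trimethyl-4-oxo-2-{2-[(triethylsilyl)oxy]propan-2-yl}hexahydropentalene-3a(1H)-carboxylate | CC[Si](CC)(CC)OC(C)(C)[C@H]1C[C@@]2(C(=O)OC)C(=O)[C@](C)(C(C)=O)C[C@H]2C1(C)C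
F14 | step 14 | (1R,3S,5S,7S)-8-hydroxy-4,4,7-trimethyl-3-{2-[(triethylsilyl)oxy]propan-2-yl}tricyclo[5.3.1.0^{1,5}]undec-8-ene-10,11-dione | C1=C(O)[C@]2(C)C[C@H]3C(C)(C)[C@@H](C(C)(C)O[Si](CC)(CC)CC)C[C@@]3(C1=O)C2=O
A1 | alternative 1 | (2R)-1-[3-((2S)-3,3-dimethyl-2-{2-[(triethylsilyl)oxy]propan-2-yl}pent-4-en-1-yl)-2,4,6-trihydroxy-5-methylphenyl]-2-methylbutan-1-one | CC[C@@H](C)C(=O)c1c(O)c(C)c(O)c(C[C@H](C(C)(C)O[Si](CC)(CC)CC)C(C)(C)C=C)c1O
A2 | alternative 1 | (1S,3S,5S,7S)-8-hydroxy-4,4,7-trimethyl-9-[(2R)-2-methylbutanoyl]-3-{2-[(triethylsilyl)oxy]propan-2-yl}tricyclo[5.3.1.0^{1,5}]undec-8-ene-10,11-dione | CC[C@@H](C)C(=O)C1=C(O)[C@]2(C)C[C@H]3C(C)(C)[C@@H](C(C)(C)O[Si](CC)(CC)CC)C[C@@]3(C1=O)C2=O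
A3 | alternative 2 | spiro[2.4]hepta-4,6-diene | C1=CC2(CC2)C=C1
A4 | alternative 2 | 2-({[tert-butyl(dimethyl)silyl]oxy}methyl)prop-2-enal | C=C(CO[Si](C)(C)C(C)(C)C)C=O
A5 | alternative 2 | 2-({[tert-butyl(dimethyl)silyl]oxy}methyl)spiro[bicyclo[2.2.1]hept-5-ene-7,1'-cyclopropane]-2-carbaldehyde, formyl group exo, enantiomer as in the SMILES | O=C[C@@]1(CO[Si](C)(C)C(C)(C)C)C[C@@H]2C=C[C@H]1C23CC3
A6 | alternative 3 | methyl 1,1,7-trimethyl-4,6-dioxo-2-{2-[(triethylsilyl)oxy]propan-2-yl}decahydroazulene-7-carboxylate, taken as the methyl ester, configuration as in the SMILES | C1C(=O)[C@](C(=O)OC)(C)C[C@H]2C(C)(C)[C@@H](C(C)(C)O[Si](CC)(CC)CC)C[C@@H]2C1=O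
A7 | alternative 3 | (1R,3S,5S,7S)-8-hydroxy-4,4,7-trimethyl-3-{2-[(triethylsilyl)oxy]propan-2-yl}tricyclo[5.3.1.0^{1,5}]undec-8-ene-10,11-dione | C1=C(O)[C@]2(C)C[C@H]3C(C)(C)[C@@H](C(C)(C)O[Si](CC)(CC)CC)C[C@@]3(C1=O)C2=O
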